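## Retrosynthetic overview

1. Lappaol A comes from its C3-carboxylic acid (borane reduction), and that from a benzyl ester. The dihydrobenzofuran is closed last, by a catalyst-controlled Rh-carbenoid C–H insertion of an aryl diazoacetate built on the finished lactone.
2. The trans-lactone comes from a γ-hydroxy tert-butyl ester, and that from an unsymmetrical 2,3-dibenzylsuccinate (imide on one side, ester on the other).
3. Key bond (C8–C8′, carrying both lactone stereocentres): oxidative heterocoupling of an Evans imide enolate with a tert-butyl ester enolate. Fe(acac)3 turns one enolate into an α-carbonyl radical (enolonium-type partner), so two normally nucleophilic α-carbons are joined. The auxiliary fixes the β-carbon; the α-carbon is set thermodynamically.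
4. Building blocks: dihydroferulic acid, 4-benzyloxy-3-methoxybenzyl chloride (used twice), tert-butyl acetate, (S)-4-benzyloxazolidinone, benzyl diazoacetate.
5. Ring order: butyrolactone first, dihydrobenzofuran second.

Assumption: Rh2(S-PTTL)4 is taken to give the (2R)-cis-dihydrobenzofuran from ortho-benzyloxy aryl diazoacetates, so the mirror-image catalyst Rh2(R-PTTL)4 is specified for the 2S centre; if the sense is opposite on this substrate, the enantiomeric catalyst is used with nothing else changed.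

## Route

Step 1
Reactants: 1 3-(4-hydroxy-3-methoxyphenyl)propanoic acid (dihydroferulic acid)
Product: 2 3-(4-hydroxy-3-iodo-5-methoxyphenyl)propanoic acid
Conditions: NIS (1.05 equiv), TsOH·H2O (10 mol %), MeCN, 0 °C → rt
Reagents that add atoms: N-iodosuccinimide, O=C1CCC(=O)N1I
Why: Electrophilic aromatic iodination in which the free phenol is the strongest director and its para position is blocked, so iodine enters the one open ortho position, as in the iodination of vanillin.

Step 2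
Reactants: 2 3-(4-hydroxy-3-iodo-5-methoxyphenyl)propanoic acid; 3 4-(benzyloxy)-3-methoxybenzyl chloride (2.2 equiv)
Product: 5 3-(4-{[4-(benzyloxy)-3-methoxybenzyl]oxy}-3-iodo-5-methoxyphenyl)propanoic acid, via bis-alkylated ester 4 (not isolated)
Conditions: K2CO3, KI (cat.), DMF, 60 °C; then NaOH (aq), MeOH–THF, 50 °C; HCl work-up
Reagents that add atoms: sodium hydroxide, [Na+].[OH-]
Why: Williamson etherification (SN2) alkylates both the phenoxide and the carboxylate, and saponification of the resulting benzylic ester in the same pot returns the free acid while the aryl ether stays intact.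

Step 3
Reactants: 5 3-(4-{[4-(benzyloxy)-3-methoxybenzyl]oxy}-3-iodo-5-methoxyphenyl)propanoic acid; 6 (4S)-4-benzyl-1,3-oxazolidin-2-one
Product: 8 (4S)-4-benzyl-3-[3-(4-{[4-(benzyloxy)-3-methoxybenzyl]oxy}-3-iodo-5-methoxyphenyl)propanoyl]-1,3-oxazolidin-2-one, via mixed pivalic anhydride 7 (not isolated)
Conditions: PivCl, Et3N, THF, −20 °C; then 6, LiCl, −20 °C → rt
Reagents that add atoms: none
Why: Mixed-anhydride N-acylation of an Evans oxazolidinone (LiCl/Et3N activation) installs the auxiliary without touching the aryl iodide or the benzylic ethers.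

Step 4
Reactants: 9 tert-butyl acetate (1.5 equiv); 3 4-(benzyloxy)-3-methoxybenzyl chloride
Product: 11 tert-butyl 3-[4-(benzyloxy)-3-methoxyphenyl]propanoate, via acetate lithium enolate 10 (not isolated)
Conditions: LDA (LiN(iPr)2, commercial solution), THF, −78 °C; then 3, DMPU, −78 → 0 °C
Reagents that add atoms: none
Why: SN2 alkylation of the lithium enolate of tert-butyl acetate, used in excess to suppress dialkylation, by the reactive electron-rich benzylic chloride gives the dihydrocinnamate ester directly.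

Step 5 (key step)
Reactants: 8 the iodoaryl propanoyl imide; 11 tert-butyl 3-[4-(benzyloxy)-3-methoxyphenyl]propanoate (2 equiv)
Product: 14 tert-butyl (2RS,3R)-2-[4-(benzyloxy)-3-methoxybenzyl]-3-(4-{[4-(benzyloxy)-3-methoxybenzyl]oxy}-3-iodo-5-methoxybenzyl)-4-[(4S)-4-benzyl-2-oxo-1,3-oxazolidin-3-yl]-4-oxobutanoate, via imide lithium enolate 12 (not isolated), via ester lithium enolate 13 (not isolated)
Conditions: LDA (3.1 equiv), THF, −78 °C, 30 min; then Fe(acac)3 (3.2 equiv), −78 °C → rt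
Reagents that add atoms: none
Why: Oxidative enolate heterocoupling in which trivalent iron oxidises one lithium enolate to an α-carbonyl radical (an enolonium-type, reversed-polarity partner) that is captured by the other enolate, so two normally nucleophilic α-carbons are joined, and the chelated Z-enolate of the (S)-benzyl imide reacts on the face opposite the benzyl group to set C3 as R while C2 forms as a mixture that step 7 corrects.

Step 6
Reactants: 14 the succinate imide/ester
Product: 15 tert-butyl (2RS,3R)-2-[4-(benzyloxy)-3-methoxybenzyl]-3-(4-{[4-(benzyloxy)-3-methoxybenzyl]oxy}-3-iodo-5-methoxybenzyl)-4-hydroxybutanoate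
Conditions: LiBH4 (2 equiv), H2O (1 equiv), Et2O–THF, 0 °C
Reagents that add atoms: none
Why: Reductive cleavage of an N-acyl oxazolidinone by LiBH4 is much faster than reduction of the tert-butyl ester, so only the imide carbonyl becomes the primary alcohol, the auxiliary is released intact, and C3, no longer α to a carbonyl, is fixed.

Step 7
Reactants: 15 the γ-hydroxy tert-butyl ester
Product: 17 (3R,4R)-3-[4-(benzyloxy)-3-methoxybenzyl]-4-(4-{[4-(benzyloxy)-3-methoxybenzyl]oxy}-3-iodo-5-methoxybenzyl)oxolan-2-one, via cis-lactone 16 (not isolated)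
Conditions: NaOMe (0.3 equiv), MeOH–THF, rt → 40 °C; AcOH quench
Reagents that add atoms: none
Why: Base-mediated lactonisation (intramolecular transesterification, 5-exo-trig) followed by enolate equilibration at the lactone α-carbon drains both C2 epimers into the thermodynamically preferred trans-(3R,4R)-lactone, the C4 centre being unable to epimerise.

Step 8
Reactants: 17 the trans-iodolactone; 18 benzyl diazoacetate
Product: 19 benzyl 2-diazo-2-[2-{[4-(benzyloxy)-3-methoxybenzyl]oxy}-5-({(3R,4R)-4-[4-(benzyloxy)-3-methoxybenzyl]-5-oxooxolan-3-yl}methyl)-3-methoxyphenyl]acetate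
Conditions: Pd(PPh3)4 (5 mol %), Ag2CO3 (0.5 equiv), Et3N (1.3 equiv), toluene, rt
Reagents that add atoms: none
Why: Zerovalent-palladium-catalysed cross-coupling of an aryl iodide with the C–H of a diazoacetate, with Ag2CO3 as halide scavenger, gives the aryl diazoacetate at room temperature without loss of dinitrogen and leaves the lactone untouched.

Step 9
Reactants: 19 the aryl diazoacetate
Product: 21 benzyl (2S,3S)-2-[4-(benzyloxy)-3-methoxyphenyl]-5-({(3R,4R)-4-[4-(benzyloxy)-3-methoxybenzyl]-5-oxooxolan-3-yl}methyl)-7-methoxy-2,3-dihydro-1-benzofuran-3-carboxylate, via cis-dihydrobenzofuran ester 20 (not isolated)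
Conditions: Rh2(R-PTTL)4 (dirhodium tetrakis[N-phthaloyl-(R)-tert-leucinate], 2 mol %), toluene, −60 °C; then KOtBu (0.2 equiv), THF, −20 → 0 °C; AcOH quench
Reagents that add atoms: none
Why: Intramolecular 1,5 C–H insertion of the rhodium carbenoid into the doubly activated benzylic ether C–H is cis-selective and catalyst-controlled (C2 set as S), base-catalysed epimerisation of the ester α-carbon then gives the more stable trans (2S,3S) ester, and because the lactone is already enantiopure any minor isomer is a separable diastereomer.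

Step 10
Reactants: 21 the trans benzyl ester
Product: 22 (2S,3S)-2-(4-hydroxy-3-methoxyphenyl)-5-{[(3R,4R)-4-(4-hydroxy-3-methoxybenzyl)-5-oxooxolan-3-yl]methyl}-7-methoxy-2,3-dihydro-1-benzofuran-3-carboxylic acid
Conditions: H2 (1 atm), 10% Pd/C, EtOAc–MeOH, rt, short reaction time
Reagents that add atoms: none
Why: Catalytic hydrogenolysis cleaves the benzyl ester and both aryl benzyl ethers in one operation under neutral conditions mild enough to leave the benzylic C2–O bond of the dihydrobenzofuran and the lactone intact.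

Step 11
Reactants: 22 the dihydrobenzofuran carboxylic acid
Product: 23 Lappaol A, (3R,4R)-3-(4-hydroxy-3-methoxybenzyl)-4-{[(2S,3R)-2-(4-hydroxy-3-methoxyphenyl)-3-(hydroxymethyl)-7-methoxy-2,3-dihydro-1-benzofuran-5-yl]methyl}oxolan-2-one
Conditions: BH3·THF (4 equiv), THF, −10 → 0 °C; MeOH quench
Reagents that add atoms: none
Why: Borane reduces a carboxylic acid through its acyloxyborane much faster than a γ-lactone, so the C3 carboxyl becomes the hydroxymethyl group with no change in spatial arrangement (the descriptor becomes 3R only through the priority switch), and the phenol borates are released on methanol quench.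

## Compound list

1 | 3-(4-hydroxy-3-methoxyphenyl)propanoic acid | COc1cc(CCC(=O)O)ccc1O | starting material
2 | 3-(4-hydroxy-3-iodo-5-methoxyphenyl)propanoic acid | COc1cc(CCC(=O)O)cc(I)c1O | intermediate
3 | 4-(benzyloxy)-3-methoxybenzyl chloride | COc1cc(CCl)ccc1OCc1ccccc1 | starting material
4 | 4-(benzyloxy)-3-methoxybenzyl 3-(4-{[4-(benzyloxy)-3-methoxybenzyl]oxy}-3-iodo-5-methoxyphenyl)propanoate | COc1cc(CCC(=O)OCc2ccc(OCc3ccccc3)c(OC)c2)cc(I)c1OCc1ccc(OCc2ccccc2)c(OC)c1 | intermediate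
5 | 3-(4-{[4-(benzyloxy)-3-methoxybenzyl]oxy}-3-iodo-5-methoxyphenyl)propanoic acid | COc1cc(CCC(=O)O)cc(I)c1OCc1ccc(OCc2ccccc2)c(OC)c1 | intermediate
6 | (4S)-4-benzyl-1,3-oxazolidin-2-one | O=C1N[C@@H](Cc2ccccc2)CO1 | starting material
7 | mixed pivalic anhydride of 5 | COc1cc(CCC(=O)OC(=O)C(C)(C)C)cc(I)c1OCc1ccc(OCc2ccccc2)c(OC)c1 | intermediate
8 | (4S)-4-benzyl-3-[3-(4-{[4-(benzyloxy)-3-methoxybenzyl]oxy}-3-iodo-5-methoxyphenyl)propanoyl]-1,3-oxazolidin-2-one | COc1cc(CCC(=O)N2[C@@H](Cc3ccccc3)COC2=O)cc(I)c1OCc1ccc(OCc2ccccc2)c(OC)c1 | intermediate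
9 | tert-butyl acetate | CC(=O)OC(C)(C)C | starting material
10 | lithium enolate of tert-butyl acetate | [Li]OC(=C)OC(C)(C)C | intermediate
11 | tert-butyl 3-[4-(benzyloxy)-3-methoxyphenyl]propanoate | COc1cc(CCC(=O)OC(C)(C)C)ccc1OCc1ccccc1 | intermediate
12 | lithium (Z)-enolate of imide 8 | COc1cc(C/C=C(\O[Li])N2[C@@H](Cc3ccccc3)COC2=O)cc(I)c1OCc1ccc(OCc2ccccc2)c(OC)c1 | intermediate
13 | lithium enolate of ester 11 | COc1cc(CC=C(O[Li])OC(C)(C)C)ccc1OCc1ccccc1 | intermediate
14 | tert-butyl (2RS,3R)-2-[4-(benzyloxy)-3-methoxybenzyl]-3-(4-{[4-(benzyloxy)-3-methoxybenzyl]oxy}-3-iodo-5-methoxybenzyl)-4-[(4S)-4-benzyl-2-oxo-1,3-oxazolidin-3-yl]-4-oxobutanoate (C2 epimers) | CC(C)(C)OC(=O)C(Cc1ccc(OCc2ccccc2)c(OC)c1)[C@@H](Cc1cc(OC)c(OCc2ccc(OCc3ccccc3)c(OC)c2)c(I)c1)C(=O)N1[C@@H](Cc2ccccc2)COC1=O | intermediate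
15 | tert-butyl (2RS,3R)-2-[4-(benzyloxy)-3-methoxybenzyl]-3-(4-{[4-(benzyloxy)-3-methoxybenzyl]oxy}-3-iodo-5-methoxybenzyl)-4-hydroxybutanoate (C2 epimers) | CC(C)(C)OC(=O)C(Cc1ccc(OCc2ccccc2)c(OC)c1)[C@@H](Cc1cc(OC)c(OCc2ccc(OCc3ccccc3)c(OC)c2)c(I)c1)CO | intermediate
16 | (3S,4R)-cis-lactone epimer of 17 | COc1cc(C[C@@H]2C(=O)OC[C@@H]2Cc2cc(OC)c(OCc3ccc(OCc4ccccc4)c(OC)c3)c(I)c2)ccc1OCc1ccccc1 | intermediate
17 | (3R,4R)-3-[4-(benzyloxy)-3-methoxybenzyl]-4-(4-{[4-(benzyloxy)-3-methoxybenzyl]oxy}-3-iodo-5-methoxybenzyl)oxolan-2-one | COc1cc(C[C@H]2C(=O)OC[C@@H]2Cc2cc(OC)c(OCc3ccc(OCc4ccccc4)c(OC)c3)c(I)c2)ccc1OCc1ccccc1 | intermediate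
18 | benzyl diazoacetate | [N-]=[N+]=CC(=O)OCc1ccccc1 | starting material
19 | benzyl 2-diazo-2-[2-{[4-(benzyloxy)-3-methoxybenzyl]oxy}-5-({(3R,4R)-4-[4-(benzyloxy)-3-methoxybenzyl]-5-oxooxolan-3-yl}methyl)-3-methoxyphenyl]acetate | COc1cc(C[C@H]2C(=O)OC[C@@H]2Cc2cc(OC)c(OCc3ccc(OCc4ccccc4)c(OC)c3)c(c2)C(=[N+]=[N-])C(=O)OCc2ccccc2)ccc1OCc1ccccc1 | intermediate
20 | benzyl (2S,3R)-cis-2-[4-(benzyloxy)-3-methoxyphenyl]-5-({(3R,4R)-4-[4-(benzyloxy)-3-methoxybenzyl]-5-oxooxolan-3-yl}methyl)-7-methoxy-2,3-dihydro-1-benzofuran-3-carboxylate | COc1cc(C[C@H]2C(=O)OC[C@@H]2Cc2cc(OC)c3c(c2)[C@@H](C(=O)OCc2ccccc2)[C@@H](c2ccc(OCc4ccccc4)c(OC)c2)O3)ccc1OCc1ccccc1 | intermediate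
21 | benzyl (2S,3S)-trans-2-[4-(benzyloxy)-3-methoxyphenyl]-5-({(3R,4R)-4-[4-(benzyloxy)-3-methoxybenzyl]-5-oxooxolan-3-yl}methyl)-7-methoxy-2,3-dihydro-1-benzofuran-3-carboxylate | COc1cc(C[C@H]2C(=O)OC[C@@H]2Cc2cc(OC)c3c(c2)[C@H](C(=O)OCc2ccccc2)[C@@H](c2ccc(OCc4ccccc4)c(OC)c2)O3)ccc1OCc1ccccc1 | intermediate
22 | (2S,3S)-2-(4-hydroxy-3-methoxyphenyl)-5-{[(3R,4R)-4-(4-hydroxy-3-methoxybenzyl)-5-oxooxolan-3-yl]methyl}-7-methoxy-2,3-dihydro-1-benzofuran-3-carboxylic acid | COc1cc(C[C@H]2C(=O)OC[C@@H]2Cc2cc(OC)c3c(c2)[C@H](C(=O)O)[C@@H](c2ccc(O)c(OC)c2)O3)ccc1O | intermediate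
23 | Lappaol A | COc1cc(C[C@H]2C(=O)OC[C@@H]2Cc2cc(OC)c3c(c2)[C@H](CO)[C@@H](c2ccc(O)c(OC)c2)O3)ccc1O | target

## Step count and risks

Total steps: 11. Longest linear sequence: 10 (steps 1, 2, 3, 5, 6, 7, 8, 9, 10, 11; step 4 is the side branch).

Steps most likely to fail:

Step 5 (oxidative heterocoupling; risk of homodimers, modest yield or erosion at C3). The fallback sets out from imide 8 and comes back at lactone 17. The same C–C bond is made with a pre-oxidised acetate partner instead of an oxidant. Enolate 12 (LDA, THF, −78 °C) is alkylated with tert-butyl bromoacetate, whose α-carbon is the electrophilic, enolonium-type partner, on the face opposite the auxiliary benzyl group to give the succinate imide F1. LiBH4 reduces the imide to the hydroxy ester F2, and NaOMe closes this to the monobenzyl lactone F3. LiN(SiMe3)2 at −78 °C gives the lactone lithium enolate F4, which chloride 3 alkylates anti to the C4 substituent, delivering 17 directly.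

Step 8 (diazoacetate cross-coupling on a hindered, electron-rich aryl iodide). The fallback sets out from 17 and comes back at 19. The diazo group is introduced after, not during, the C–C coupling. The Reformatsky reagent F5 (from benzyl bromoacetate and Zn in THF) is arylated by 17 with Pd(dba)2/P(tBu)3 (zerovalent palladium, α-arylation of a zinc enolate) to give the benzyl arylacetate F6. Regitz diazo transfer (4-acetamidobenzenesulfonyl azide, DBU, MeCN) then converts F6 into 19.

Step 9 (late-stage carbenoid C–H insertion; level and sense of catalyst control on this substrate). The fallback sets out from 17 and comes back at 23, replacing the carbenoid ring closure by a palladium oxyarylation. DDQ (CH2Cl2–H2O) removes the electron-rich 4-benzyloxy-3-methoxybenzyl group to give the iodophenol lactone F7. Heteroannulation of F7 with (E)-4-O-benzylconiferyl alcohol F8 (made from coniferyl alcohol, BnBr and K2CO3) under Pd(OAc)2/Ag2CO3 in acetone adds the aryl carbon and the phenol oxygen across the E-alkene, which keeps aryl and hydroxymethyl trans. This gives di-O-benzyl Lappaol A F9 together with its (2R,3S) ring diastereomer F10 (about 1:1, separable because the lactone is already enantiopure). Hydrogenolysis of F9 (H2, Pd/C) gives 23, so steps 8, 10 and 11 are no longer needed; the price is that this closure is not stereocontrolled at the new ring.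

## Further compounds

F1 | step 5 | tert-butyl (3R)-4-[(4S)-4-benzyl-2-oxo-1,3-oxazolidin-3-yl]-3-(4-{[4-(benzyloxy)-3-methoxybenzyl]oxy}-3-iodo-5-methoxybenzyl)-4-oxobutanoate | CC(C)(C)OC(=O)C[C@@H](Cc1cc(OC)c(OCc2ccc(OCc3ccccc3)c(OC)c2)c(I)c1)C(=O)N1[C@@H](Cc2ccccc2)COC1=O
F2 | step 5 | tert-butyl (3R)-3-(4-{[4-(benzyloxy)-3-methoxybenzyl]oxy}-3-iodo-5-methoxybenzyl)-4-hydroxybutanoate | CC(C)(C)OC(=O)C[C@@H](Cc1cc(OC)c(OCc2ccc(OCc3ccccc3)c(OC)c2)c(I)c1)CO
F3 | step 5 | (4R)-4-(4-{[4-(benzyloxy)-3-methoxybenzyl]oxy}-3-iodo-5-methoxybenzyl)oxolan-2-one | O=C1C[C@@H](Cc2cc(OC)c(OCc3ccc(OCc4ccccc4)c(OC)c3)c(I)c2)CO1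
F4 | step 5 | lithium enolate of lactone F3 | [Li]OC1=C[C@@H](Cc2cc(OC)c(OCc3ccc(OCc4ccccc4)c(OC)c3)c(I)c2)CO1
F5 | step 8 | bromo[2-(benzyloxy)-2-oxoethyl]zinc (Reformatsky reagent) | Br[Zn]CC(=O)OCc1ccccc1
F6 | step 8 | benzyl 2-[2-{[4-(benzyloxy)-3-methoxybenzyl]oxy}-5-({(3R,4R)-4-[4-(benzyloxy)-3-methoxybenzyl]-5-oxooxolan-3-yl}methyl)-3-methoxyphenyl]acetate | COc1cc(C[C@H]2C(=O)OC[C@@H]2Cc2cc(OC)c(OCc3ccc(OCc4ccccc4)c(OC)c3)c(c2)CC(=O)OCc2ccccc2)ccc1OCc1ccccc1
F7 | step 9 | (3R,4R)-3-[4-(benzyloxy)-3-methoxybenzyl]-4-(4-hydroxy-3-iodo-5-methoxybenzyl)oxolan-2-one | COc1cc(C[C@H]2C(=O)OC[C@@H]2Cc2cc(OC)c(O)c(I)c2)ccc1OCc1ccccc1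
F8 | step 9 | (E)-3-[4-(benzyloxy)-3-methoxyphenyl]prop-2-en-1-ol | COc1cc(/C=C/CO)ccc1OCc1ccccc1
F9 | step 9 | (3R,4R)-3-[4-(benzyloxy)-3-methoxybenzyl]-4-({(2S,3R)-2-[4-(benzyloxy)-3-methoxyphenyl]-3-(hydroxymethyl)-7-methoxy-2,3-dihydro-1-benzofuran-5-yl}methyl)oxolan-2-one | COc1cc(C[C@H]2C(=O)OC[C@@H]2Cc2cc(OC)c3c(c2)[C@H](CO)[C@@H](c2ccc(OCc4ccccc4)c(OC)c2)O3)ccc1OCc1ccccc1
F10 | step 9 | (2R,3S)-dihydrobenzofuran diastereomer of F9 | COc1cc(C[C@H]2C(=O)OC[C@@H]2Cc2cc(OC)c3c(c2)[C@@H](CO)[C@H](c2ccc(OCc4ccccc4)c(OC)c2)O3)ccc1OCc1ccccc1
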